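**Retrosynthetic overview**
1. Target ⇒ 2,4-diol 6-(4-methoxybenzoate): the C2 angelate goes on last, the tertiary C4–OH stays free. The five-membered ring is the second ring formed, closed at C3–C4 by aldol addition of a C2 methyl-ketone enolate to a C4 isopropyl ketone, with the C2 carbonyl reduced in the same flask.
2. Diketone ⇒ C1-vinyl ketone (Tsuji–Wacker) ⇒ acyclic triene: the seven-membered ring is the first ring formed, by ring-closing metathesis at C8=C9 (allyl on C1, methallyl on C6).
3. Triene ketone ⇒ β-hydroxy acid (C6–OH acylated once, as the final 4-methoxybenzoate; CO2H → isopropyl ketone) ⇒ allylic β-hydroxy ester: one dianionic Ireland–Claisen rearrangement makes the C1–C5 bond, quaternary C1 and C5, relayed from the C6 carbinol.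
4. Allylic ester ⇒ (E)-3-methylhexa-2,5-dien-1-ol (carboalumination of pent-1-en-4-yne) + ethyl (3S)-3-hydroxy-5-methylhex-5-enoate (from ethyl (3R)-4-chloro-3-hydroxybutanoate).
5. Enabling feature: C2 and C4 both carry oxygen and are bridged only by the CH2 C3, and they sit on the vicinal ring carbons C1 (quaternary) and C5 of the seven-membered ring. At the ketone level this is a 1,4-diketone whose C2 carbonyl can enolise only toward C3 and whose C4 carbonyl is flanked by the C6 acyloxy group.

Key step: step 10

Remark: locants C1–C10 are the daucane locants of the target (five-membered ring C1–C2–C3–C4–C5, seven-membered ring C1–C5–C6–C7–C8–C9–C10; CH3 on C1 and C8, isopropyl on C4, C8=C9). Pent-1-en-4-yne, ethyl (3R)-4-chloro-3-hydroxybutanoate, the two Grignard reagents, 4-methoxybenzoyl chloride and angelic acid are taken as purchased.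

**Step 1**
Reactants: 1 pent-1-en-4-yne
Product: 4 (2E)-3-methylhexa-2,5-dien-1-ol, via alkenyldimethylalane 2 (not isolated), via lithium alkenylaluminate 3 (not isolated)
Conditions: AlMe3 (2 equiv), Cp2ZrCl2 (0.2 equiv), CH2Cl2, 0 → 23 °C; excess AlMe3 evaporated; n-BuLi (1 equiv), hexane/THF, −78 °C; (CH2O)n, −78 → 23 °C; aq. HCl
Reagents that add atoms: trimethylaluminium, C[Al](C)C; formaldehyde (as paraformaldehyde), C=O
Why: Negishi carboalumination adds methyl and aluminium syn across the terminal alkyne and the aluminate 3 is hydroxymethylated with retention, so the allyl group ends trans to CH2OH (E), the geometry that later sets C1.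

**Step 2**
Reactants: 5 ethyl (3R)-4-chloro-3-hydroxybutanoate
Product: 6 ethyl 2-[(2R)-oxiran-2-yl]acetate
Conditions: Ag2O (1.2 equiv), 1,2-dimethoxyethane, 60 °C, exclusion of light
Reagents that add atoms: none
Why: Silver-assisted intramolecular displacement of chloride by the neighbouring hydroxyl (halohydrin-to-epoxide closure) needs no added base, which the base-labile β,γ-epoxy ester requires, and leaves the carbinol centre untouched.

**Step 3**
Reactants: 6 ethyl 2-[(2R)-oxiran-2-yl]acetate
Product: 7 ethyl (3S)-3-hydroxy-5-methylhex-5-enoate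
Conditions: CH2=C(CH3)MgBr (1.3 equiv), CuI (0.1 equiv), THF, −40 °C; aq. NH4Cl
Reagents that add atoms: isopropenylmagnesium bromide, C=C(C)[Mg]Br
Why: Copper-catalysed Grignard opening of the terminal epoxide at its CH2 carbon (SN2) outpaces addition to the ester at −40 °C; no bond to the stereocentre is broken, and the descriptor changes from R to S only because the CIP ranking of the two CH2 groups changes.

**Step 4**
Reactants: 7 ethyl (3S)-3-hydroxy-5-methylhex-5-enoate; 4 (2E)-3-methylhexa-2,5-dien-1-ol
Product: 8 (2E)-3-methylhexa-2,5-dien-1-yl (3S)-3-hydroxy-5-methylhex-5-enoate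
Conditions: Ti(OEt)4 (0.2 equiv), toluene, 100 °C, EtOH distilled off
Reagents that add atoms: none
Why: Titanate-catalysed transesterification is neutral, tolerates the free β-hydroxyl and the alkenes, and is driven by removal of ethanol.

**Step 5**
Reactants: 8 (2E)-3-methylhexa-2,5-dien-1-yl (3S)-3-hydroxy-5-methylhex-5-enoate
Product: 10 (2S,3S)-3-ethenyl-2-[(1S)-1-hydroxy-3-methylbut-3-en-1-yl]-3-methylhex-5-enoic acid, via dilithium dianion 9 (not isolated)
Conditions: LiN(iPr)2 (2.1 equiv), THF, −78 °C; then 23 → 55 °C; aq. HCl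
Reagents that add atoms: none
Why: Dianionic Ireland–Claisen rearrangement: the lithium chelate 9 fixes the enolate oxygen cis to C6, the allyl terminus is delivered through a chair transition state to the enolate face anti to the methallyl group on C6 (the sense of the Fráter–Seebach alkylation, C5 anti to the C6 oxygen), and the E alkene places the allyl group pseudo-equatorial and the methyl pseudo-axial, which sets the quaternary C1 together with the C1–C5 bond.

**Step 6**
Reactants: 10 (2S,3S)-3-ethenyl-2-[(1S)-1-hydroxy-3-methylbut-3-en-1-yl]-3-methylhex-5-enoic acid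
Product: 11 (2S,3S)-3-ethenyl-2-[(1S)-1-(4-methoxybenzoyloxy)-3-methylbut-3-en-1-yl]-3-methylhex-5-enoic acid
Conditions: 4-MeOC6H4COCl (2.2 equiv), pyridine, DMAP (0.1 equiv), CH2Cl2, 0 → 23 °C; then THF/aq. NaHCO3, acidify to pH 3
Reagents that add atoms: 4-methoxybenzoyl chloride, COc1ccc(cc1)C(Cl)=O
Why: DMAP-catalysed acylation of the secondary alcohol installs the ester that the target carries at C6, so it also serves as the protecting group for the rest of the route; the mixed anhydride formed at the carboxyl group is hydrolysed in the basic work-up.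

**Step 7**
Reactants: 11 (2S,3S)-3-ethenyl-2-[(1S)-1-(4-methoxybenzoyloxy)-3-methylbut-3-en-1-yl]-3-methylhex-5-enoic acid
Product: 13 (4S,5S)-5-ethenyl-2,5-dimethyl-4-[(1S)-1-(4-methoxybenzoyloxy)-3-methylbut-3-en-1-yl]oct-7-en-3-one, via acid chloride 12 (not isolated)
Conditions: (COCl)2, DMF (cat.), CH2Cl2, 0 → 23 °C, evaporate; then iPrMgCl (1.1 equiv), Fe(acac)3 (3 mol %), THF, −78 °C
Reagents that add atoms: isopropylmagnesium chloride, CC(C)[Mg]Cl; oxalyl chloride, O=C(Cl)C(Cl)=O (its chlorine remains only in 12)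
Why: Iron-catalysed acyl cross-coupling of acid chloride 12 with the secondary Grignard reagent is faster at −78 °C than addition to the aryl ester or to the product ketone and does not epimerise C5.

**Step 8**
Reactants: 13 (4S,5S)-5-ethenyl-2,5-dimethyl-4-[(1S)-1-(4-methoxybenzoyloxy)-3-methylbut-3-en-1-yl]oct-7-en-3-one
Product: 14 (1S,6S,7S)-6-ethenyl-3,6-dimethyl-7-(2-methylpropanoyl)cyclohept-3-en-1-yl 4-methoxybenzoate
Conditions: second-generation Grubbs catalyst RuCl2(=CHPh)(PCy3)(H2IMes) (5 mol %), CH2Cl2 (5 mM), 40 °C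
Reagents that add atoms: none
Why: Ring-closing metathesis initiates at the unhindered allyl group and closes onto the methallyl 1,1-disubstituted alkene to give the trisubstituted C8=C9 bond of the seven-membered ring, whereas the neopentyl vinyl group on C1 initiates poorly and could pair with the allyl carbene only in a four-membered ring.

**Step 9**
Reactants: 14 (1S,6S,7S)-6-ethenyl-3,6-dimethyl-7-(2-methylpropanoyl)cyclohept-3-en-1-yl 4-methoxybenzoate
Product: 15 (1S,6R,7S)-6-acetyl-3,6-dimethyl-7-(2-methylpropanoyl)cyclohept-3-en-1-yl 4-methoxybenzoate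
Conditions: PdCl2 (0.2 equiv), CuCl (1 equiv), O2 (1 atm), DMF/H2O 7:1, 23–40 °C
Reagents that add atoms: water, O
Why: Tsuji–Wacker oxidation (Markovnikov hydroxypalladation, then β-hydride elimination) converts the monosubstituted vinyl group into the methyl ketone, the trisubstituted ring alkene being inert to PdCl2 under these conditions.

**Step 10**
Reactants: 15 (1S,6R,7S)-6-acetyl-3,6-dimethyl-7-(2-methylpropanoyl)cyclohept-3-en-1-yl 4-methoxybenzoate
Product: 18 (1R,2R,4R,5S,6S)-2,4-dihydroxydauc-8-en-6-yl 4-methoxybenzoate, via lithium enolate 16 (not isolated), via ketol 17 (not isolated)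
Conditions: LiN(SiMe3)2 (1.1 equiv), THF, −78 °C, then −45 °C (15 min); MeOH, −78 °C; then NaBH4 (2 equiv), CeCl3·7H2O (1 equiv), −78 → −20 °C; aq. NH4Cl
Reagents that add atoms: none
Why: LiN(SiMe3)2 can deprotonate kinetically only at C3 of the C2 ketone (C1 is quaternary; C5–H and the isopropyl methine beside the C4 ketone are tertiary and shielded), and the lithium enolate 16 adds to the C4 ketone in an intramolecular aldol addition, the closest known type being the base-mediated cyclopentanol-forming aldolisation of 1,4-diketones. The five-membered ring closes in the 5-(enolexo)-exo-trig mode across the trans-disposed C1 and C5 substituents and so is trans-fused to the seven-membered ring. At C4 the isopropyl group turns away from C6 while lithium bridges the C4 oxygen and the C6 ester, so the hydroxyl ends cis to C6 and to the C1 methyl; because lithium aldolates of ketone–ketone aldols revert on brief warming, any minor C4 epimer should drain through 16 into this chelated, less crowded aldolate. Protonation at −78 °C and immediate Luche reduction remove the C2 carbonyl before retro-aldol cleavage, dehydration or acyl migration can set in, and hydride attacks C2 anti to the angular C1 methyl (as in 17-oxo steroids), which places the C2 hydroxyl cis to that methyl and to the C4 hydroxyl. The step needs C3-over-C5 enolisation, secured by the quaternary C1 and the low temperature (which also protects the β-acyloxy ketone from elimination), and ketone-over-ester reduction, secured by NaBH4 below −20 °C.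

**Step 11**
Reactants: 18 (1R,2R,4R,5S,6S)-2,4-dihydroxydauc-8-en-6-yl 4-methoxybenzoate
Product: 19 (1R,2R,4R,5S,6S)-4-hydroxy-2-[(2Z)-2-methylbut-2-enoyloxy]dauc-8-en-6-yl 4-methoxybenzoate (CNP0204191.1)
Conditions: angelic acid (3 equiv), 2,4,6-Cl3C6H2COCl (3 equiv), Et3N (3 equiv), toluene, 23 °C; then 18, toluene, 80 °C
Reagents that add atoms: angelic acid [(2Z)-2-methylbut-2-enoic acid], C/C=C(/C)C(=O)O
Why: Acylation through the mixed anhydride with 2,4,6-trichlorobenzoic acid without nucleophilic catalyst (Yamaguchi esterification in its non-isomerising form) esterifies the secondary C2 hydroxyl, keeps the Z geometry of the acid, and leaves the tertiary C4 hydroxyl free.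

**Compound list**
1 | pent-1-en-4-yne | C=CCC#C | starting material
2 | dimethyl[(1E)-2-methylpenta-1,4-dien-1-yl]alane | C=CC/C(C)=C/[Al](C)C | intermediate
3 | lithium butyl(dimethyl)[(1E)-2-methylpenta-1,4-dien-1-yl]aluminate | [Li+].C=CC/C(C)=C/[Al-](C)(C)CCCC | intermediate
4 | (2E)-3-methylhexa-2,5-dien-1-ol | C=CC/C(C)=C/CO | intermediate
5 | ethyl (3R)-4-chloro-3-hydroxybutanoate | CCOC(=O)C[C@@H](O)CCl | starting material
6 | ethyl 2-[(2R)-oxiran-2-yl]acetate | CCOC(=O)C[C@@H]1CO1 | intermediate
7 | ethyl (3S)-3-hydroxy-5-methylhex-5-enoate | CCOC(=O)C[C@@H](O)CC(C)=C | intermediate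
8 | (2E)-3-methylhexa-2,5-dien-1-yl (3S)-3-hydroxy-5-methylhex-5-enoate | C=CC/C(C)=C/COC(=O)C[C@@H](O)CC(C)=C | intermediate
9 | dilithium enolate-alkoxide (dianion) of 8, enolate oxygen cis to C6 | [Li+].[Li+].C=CC/C(C)=C/CO/C([O-])=C/[C@@H]([O-])CC(C)=C | intermediate
10 | (2S,3S)-3-ethenyl-2-[(1S)-1-hydroxy-3-methylbut-3-en-1-yl]-3-methylhex-5-enoic acid | C=C[C@](C)(CC=C)[C@@H]([C@@H](O)CC(C)=C)C(=O)O | intermediate
11 | (2S,3S)-3-ethenyl-2-[(1S)-1-(4-methoxybenzoyloxy)-3-methylbut-3-en-1-yl]-3-methylhex-5-enoic acid | C=C[C@](C)(CC=C)[C@@H]([C@@H](OC(=O)c1ccc(OC)cc1)CC(C)=C)C(=O)O | intermediate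
12 | (2S,3S)-3-ethenyl-2-[(1S)-1-(4-methoxybenzoyloxy)-3-methylbut-3-en-1-yl]-3-methylhex-5-enoyl chloride | C=C[C@](C)(CC=C)[C@@H]([C@@H](OC(=O)c1ccc(OC)cc1)CC(C)=C)C(Cl)=O | intermediate
13 | (4S,5S)-5-ethenyl-2,5-dimethyl-4-[(1S)-1-(4-methoxybenzoyloxy)-3-methylbut-3-en-1-yl]oct-7-en-3-one | C=C[C@](C)(CC=C)[C@@H]([C@@H](OC(=O)c1ccc(OC)cc1)CC(C)=C)C(=O)C(C)C | intermediate
14 | (1S,6S,7S)-6-ethenyl-3,6-dimethyl-7-(2-methylpropanoyl)cyclohept-3-en-1-yl 4-methoxybenzoate | C=C[C@]1(C)CC=C(C)C[C@H](OC(=O)c2ccc(OC)cc2)[C@H]1C(=O)C(C)C | intermediate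
15 | (1S,6R,7S)-6-acetyl-3,6-dimethyl-7-(2-methylpropanoyl)cyclohept-3-en-1-yl 4-methoxybenzoate | CC(=O)[C@]1(C)CC=C(C)C[C@H](OC(=O)c2ccc(OC)cc2)[C@H]1C(=O)C(C)C | intermediate
16 | lithium enolate of 15 at C2–C3 | [Li+].C=C([O-])[C@]1(C)CC=C(C)C[C@H](OC(=O)c2ccc(OC)cc2)[C@H]1C(=O)C(C)C | intermediate
17 | (1R,4R,5S,6S)-4-hydroxy-2-oxodauc-8-en-6-yl 4-methoxybenzoate (ketol) | O=C1C[C@@](O)(C(C)C)[C@@H]2[C@@H](OC(=O)c3ccc(OC)cc3)CC(C)=CC[C@]21C | intermediate
18 | (1R,2R,4R,5S,6S)-2,4-dihydroxydauc-8-en-6-yl 4-methoxybenzoate | O[C@@H]1C[C@@](O)(C(C)C)[C@@H]2[C@@H](OC(=O)c3ccc(OC)cc3)CC(C)=CC[C@]21C | intermediate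
19 | (1R,2R,4R,5S,6S)-4-hydroxy-2-[(2Z)-2-methylbut-2-enoyloxy]dauc-8-en-6-yl 4-methoxybenzoate (CNP0204191.1) | C/C=C(/C)C(=O)O[C@@H]1C[C@@](O)(C(C)C)[C@@H]2[C@@H](OC(=O)c3ccc(OC)cc3)CC(C)=CC[C@]21C | target

**Step count and risks**
Total step count: 11. Longest linear sequence: 10 steps (steps 2 to 11, from 5 to 19).

Steps most likely to fail:

1. Step 5. What may go wrong: fragmentation of the ester dianion to a ketene before the slow rearrangement at the fully substituted allyl terminus, base-induced migration of the skipped diene, or erosion of facial control. Fallback, setting out from 8 and returning at 10: the C6 hydroxyl is silylated to give the tert-butyldimethylsilyl ether F1 (tBuMe2SiCl, imidazole, DMF). F1 is enolised with LiN(iPr)2 in THF/DMPU at −78 °C and trapped with Me3SiCl to give the (Z)-silyl ketene acetal F2, which has the same enolate geometry as 9 (OSiMe3 cis to C6). F2 should rearrange between 23 and 60 °C through a chair transition state (Ireland–Claisen rearrangement) to the trimethylsilyl ester F3. Aqueous work-up hydrolyses F3 to the silyl ether acid F4, and HF·pyridine in THF returns 10. Facial control then rests on the silyloxy-bearing C6 alone and is less secure, so a diastereomer separation may be needed.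

2. Step 10. What may go wrong: migration of the 4-methoxybenzoyl group to the tertiary alkoxide, β-elimination of 4-methoxybenzoate from the C4 ketone after proton transfer to C5, or poor facial selectivity of hydride delivery. Fallback, setting out from 15 and returning at 17: soft enolisation (Me3SiOTf, Et3N, CH2Cl2, −78 °C) gives the trimethylsilyl enol ether F5. TiCl4 (CH2Cl2, −78 °C) should then effect an intramolecular Mukaiyama aldol addition in which titanium binds the C4 ketone and the C6 ester, so that no basic alkoxide is present. Aqueous work-up gives ketol 17 as an isolated compound, which is reduced to 18 with NaBH4 and CeCl3·7H2O in MeOH at −78 °C.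

3. Step 9. What may go wrong: anti-Markovnikov attack of water at the neopentyl vinyl group (aldehyde formation) or stalling of the catalyst. Fallback, setting out from 14 and returning at 15: Mukaiyama hydration (Co(acac)2, PhSiH3, O2, iPrOH, 23 °C) is a hydrogen-atom-transfer process that is Markovnikov by radical stability and should be faster at the monosubstituted alkene than at the ring trisubstituted one. It should give the secondary alcohol F6 (both C2 epimers), which Dess–Martin periodinane (CH2Cl2, NaHCO3) oxidises to diketone 15.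

**Further compounds**
F1 | step 5 | (2E)-3-methylhexa-2,5-dien-1-yl (3S)-3-[(tert-butyldimethylsilyl)oxy]-5-methylhex-5-enoate | C=CC/C(C)=C/COC(=O)C[C@@H](O[Si](C)(C)C(C)(C)C)CC(C)=C
F2 | step 5 | (Z)-O-trimethylsilyl ketene acetal of F1 | C=CC/C(C)=C/CO/C(O[Si](C)(C)C)=C/[C@@H](O[Si](C)(C)C(C)(C)C)CC(C)=C
F3 | step 5 | trimethylsilyl (2S,3S)-2-[(1S)-1-[(tert-butyldimethylsilyl)oxy]-3-methylbut-3-en-1-yl]-3-ethenyl-3-methylhex-5-enoate | C=C[C@](C)(CC=C)[C@@H]([C@@H](O[Si](C)(C)C(C)(C)C)CC(C)=C)C(=O)O[Si](C)(C)C
F4 | step 5 | (2S,3S)-2-[(1S)-1-[(tert-butyldimethylsilyl)oxy]-3-methylbut-3-en-1-yl]-3-ethenyl-3-methylhex-5-enoic acid | C=C[C@](C)(CC=C)[C@@H]([C@@H](O[Si](C)(C)C(C)(C)C)CC(C)=C)C(=O)O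
F5 | step 10 | trimethylsilyl enol ether of 15 at C2–C3 | C=C(O[Si](C)(C)C)[C@]1(C)CC=C(C)C[C@H](OC(=O)c2ccc(OC)cc2)[C@H]1C(=O)C(C)C
F6 | step 9 | 6-(1-hydroxyethyl) analogue of 15 (C2 carbinol, both epimers) | CC(O)[C@]1(C)CC=C(C)C[C@H](OC(=O)c2ccc(OC)cc2)[C@H]1C(=O)C(C)C
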